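**Retrosynthetic overview**
1. Numbering (lignan): ring A is the fused arene C1–C6 (OMe on C3, OH on C4). Ring B is the carbocycle C1–C7–C8–C8'–C7'–C6. Ring C is the pendant aryl C1'–C6' (OMe on C3', OH on C4'). C9 sits on C8 and C9' on C8'.
2. The sulfate goes onto O9' in the last step but one. O9' and O9 are distinct from the start, because C9' enters as a hindered chiral ester and C9 as a methyl ester.
3. Ring B is cut at C1–C7 and at C7'–C8'. This is a formal [3+3] union of the C7'–C6–C1 unit of a δ-aryl para-quinone methide (ring C quinoid, ring A on C7') with the C8'–C8–C7 unit of an itaconate diester.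
4. Enabling feature: C7' sits on C1', para to O4'–H of ring C, so it can be a quinone methide carbon (the electrophile of lignan biosynthesis). C1 of ring A is para to O4–H, so it is a phenolate carbon nucleophile. C7, C8, C9, C8' and C9' are the five carbons of itaconic acid, nucleophilic at C8' and electrophilic at C7.
5. Rings A and C are bought. Ring B is the only ring made (step 4), together with C7', C8' and C8. A bromine on C5' (isolable quinone methide, blocked ring C) and the 8-phenylmenthyl ester are removed later at no extra step.

Key step: step 4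

Assumption: (−)-8-phenylmenthol is taken to be the antipode that favours the C7' configuration drawn; should the addition prefer the other face, (+)-8-phenylmenthol is used and nothing else changes.

Step 1
Reactants: 1 2-bromo-6-methoxyphenol; 2 isovanillin (3-hydroxy-4-methoxybenzaldehyde)
Product: 4 5-[(3-bromo-5-methoxy-4-oxocyclohexa-2,5-dien-1-ylidene)methyl]-2-methoxyphenyl acetate (para-quinone methide; E/Z mixture), via Mannich base 3 (not isolated)
Conditions: piperidine (2.2 equiv), toluene, 110 °C, azeotropic removal of water; then Ac2O (4 equiv), 80 °C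
Reagents that add atoms: acetic anhydride CC(=O)OC(C)=O
Why: Mannich-type condensation of the iminium ion of 2 at the only free activated position of 1 (para to OH, both ortho positions blocked) followed by acetylative elimination of piperidine is the standard entry to 2,6-disubstituted para-quinone methides; it should also acetylate O4 of ring A, and it creates no stereocentre (the E/Z isomers converge once ring C aromatises).

Step 2
Reactants: 5 itaconic anhydride; 6 (−)-8-phenylmenthol
Product: 7 4-[(−)-8-phenylmenthyl] hydrogen itaconate
Conditions: toluene, 110 °C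
Reagents that add atoms: none
Why: Alcoholysis of a cyclic anhydride should open 5 at its non-conjugated, more electrophilic carbonyl (the known regiochemistry of itaconic anhydride), which places the chiral ester on C9', leaves the conjugated C9 acid free and does not touch the stereocentres of 6.

Step 3
Reactants: 7 4-[(−)-8-phenylmenthyl] hydrogen itaconate
Product: 8 1-methyl 4-[(−)-8-phenylmenthyl] itaconate
Conditions: MeI, KHCO3, DMF, 23 °C
Reagents that add atoms: iodomethane CI
Why: SN2 O-alkylation of the carboxylate should give the mixed diester, since hydrogen carbonate is too weak a base to move the exocyclic double bond.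

Step 4
Reactants: 8 1-methyl 4-[(−)-8-phenylmenthyl] itaconate; 4 para-quinone methide
Product: 11 3-methyl 2-[(−)-8-phenylmenthyl] (1S,2R,3R)-1-(3-bromo-4-hydroxy-5-methoxyphenyl)-7-hydroxy-6-methoxy-1,2,3,4-tetrahydronaphthalene-2,3-dicarboxylate, via lithium dienolate 9 (not isolated), via 1,6-adduct 10 (not isolated)
Conditions: LiN(iPr)2 (1.05 equiv), THF, −78 °C; 4 in THF, −78 °C; then NaOMe (5 equiv), MeOH, −78 → 50 °C, argon; aq. HCl; chromatography to remove the minor diastereomer
Reagents that add atoms: none
Why: Proposed new method: the lithium dienolate 9 attacks through C8' (the α-selectivity known for itaconate dienolates with carbonyl electrophiles) the exocyclic carbon C7' of 4 in a 1,6-conjugate addition that aromatises ring C (bond C7'–C8'), then methoxide frees the ring A phenolate, whose carbon C1 para to O4 adds to the acrylate terminus C7 and rearomatises by proton shift (bond C1–C7), so that 4 acts as a C7'–C6–C1 unit and 8 as a C8'–C8–C7 unit of a formal [3+3] annulation. The closest known reaction types are the 1,6-addition of ester enolates and malonates to δ-aryl para-quinone methides, the Michael addition of lithium enolates of 8-phenylmenthyl esters to enoates, the acid-promoted [3+2] indane annulations in which a δ-aryl para-quinone methide reacts at the same three atoms, and intramolecular Friedel–Crafts-type Michael additions of phenols, whereas their union with an itaconate in one flask is new. Ring B is the only ring closed, by 6-endo-trig attack of C1 on C7=C8. C7' is set in the irreversible first addition, where the cumyl phenyl group of the ester covers one face of the dienolate and an open antiperiplanar transition state with the C8 substituent turned away from ring A passes this bias on to C7', and the minor C7' series stays a separable diastereomer because the ester remains attached, while C8' and C8 both lie next to ester carbonyls and are equilibrated by NaOMe to the all-equatorial 7',8'-trans-8,8'-trans array. The step needs C8' over C7 attack of the dienolate (kinetic lithium dienolate at −78 °C), C1 over C5 attack of ring A (C5 is squeezed between O4 and C6) and ring A over ring C, which is secured because C3' and C5' carry OMe and Br and the para carbon C1' could only close a reversible 5-endo-trig spiro ring, the reason why C7 is an acrylate carbon and not a halide. Methoxide addition to the acrylate and drift of C7=C8 into conjugation with C9' are reversible, so only the ring closure drains these equilibria.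

Step 5
Reactants: 11 tetralin diester
Product: 12 (−)-8-phenylmenthyl (1S,2R,3R)-1-(3-bromo-4-hydroxy-5-methoxyphenyl)-7-hydroxy-3-(hydroxymethyl)-6-methoxy-1,2,3,4-tetrahydronaphthalene-2-carboxylate
Conditions: LiBH4 (4 equiv), THF, 0 → 40 °C; H2O work-up
Reagents that add atoms: none
Why: Chemoselective borohydride reduction of an ester should convert the unhindered equatorial methyl ester at C9, while the neopentyl-like 8-phenylmenthyl ester at C9' resists both hydride and lactonisation by the new alkoxide, and no stereocentre is touched.

Step 6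
Reactants: 12 hydroxymethyl ester
Product: 13 (−)-8-phenylmenthyl (1S,2R,3R)-7-(benzyloxy)-1-[4-(benzyloxy)-3-bromo-5-methoxyphenyl]-3-[(benzyloxy)methyl]-6-methoxy-1,2,3,4-tetrahydronaphthalene-2-carboxylate
Conditions: BnBr (3.6 equiv), NaH (3.5 equiv), Bu4NI (cat.), DMF, 0 → 23 °C
Reagents that add atoms: benzyl bromide BrCc1ccccc1
Why: A threefold Williamson ether synthesis should cap O4, O4' and O9 in one operation, and C8' already holds its thermodynamic configuration, so the base cannot harm it.

Step 7
Reactants: 13 tribenzyl ether ester
Product: 14 {(1S,2R,3R)-7-(benzyloxy)-1-[4-(benzyloxy)-3-bromo-5-methoxyphenyl]-3-[(benzyloxy)methyl]-6-methoxy-1,2,3,4-tetrahydronaphthalen-2-yl}methanol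
Conditions: LiAlH4, THF, 0 → 40 °C; H2O work-up
Reagents that add atoms: none
Why: LiAlH4 reduction of the ester, the standard reductive removal of an 8-phenylmenthyl group, should free O9'–H as the only hydroxyl group of the molecule and return 6 without touching a stereocentre.

Step 8
Reactants: 14 primary alcohol
Product: 15 sodium {(1S,2R,3R)-7-(benzyloxy)-1-[4-(benzyloxy)-3-bromo-5-methoxyphenyl]-3-[(benzyloxy)methyl]-6-methoxy-1,2,3,4-tetrahydronaphthalen-2-yl}methyl sulfate
Conditions: SO3·pyridine (4 equiv), pyridine, 23 → 40 °C; then aq. NaHCO3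
Reagents that add atoms: sulfur trioxide–pyridine complex O=S(=O)=O.c1ccncc1; sodium hydrogen carbonate [Na+].OC([O-])=O
Why: O-sulfation of a primary alcohol with a sulfur trioxide–amine complex should be regiospecific here, because every other oxygen is etherified.

Step 9
Reactants: 15 sodium sulfate ester
Product: 16 (+)-isolariciresinol 9'-O-(hydrogen sulfate), the target
Conditions: H2 (1 atm), Pd/C (10 wt %), MeOH, 23 °C, short contact time; cold reversed-phase (C18) desalting, lyophilisation
Reagents that add atoms: none
Why: Catalytic hydrogenolysis should cleave the three benzyl ethers and the C5'–Br bond in one operation while the alkyl sulfate monoester and the doubly benzylic C7'–H survive, and the one equivalent of HBr released turns the sodium salt into the free hydrogen sulfate.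

**Compound list**
1 | 2-bromo-6-methoxyphenol | COc1cccc(Br)c1O | starting material
2 | isovanillin (3-hydroxy-4-methoxybenzaldehyde) | COc1ccc(C=O)cc1O | starting material
3 | Mannich base, 2-bromo-4-[(3-hydroxy-4-methoxyphenyl)(piperidin-1-yl)methyl]-6-methoxyphenol (racemic) | COc1cc(C(N2CCCCC2)c2ccc(OC)c(O)c2)cc(Br)c1O | intermediate
4 | 5-[(3-bromo-5-methoxy-4-oxocyclohexa-2,5-dien-1-ylidene)methyl]-2-methoxyphenyl acetate (E/Z mixture) | COC1=CC(=Cc2ccc(OC)c(OC(C)=O)c2)C=C(Br)C1=O | intermediate
5 | itaconic anhydride (3-methylideneoxolane-2,5-dione) | C=C1CC(=O)OC1=O | starting material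
6 | (−)-8-phenylmenthol, (1R,2S,5R)-5-methyl-2-(2-phenylpropan-2-yl)cyclohexan-1-ol | O[C@@H]1C[C@H](C)CC[C@H]1C(C)(C)c1ccccc1 | starting material
7 | 4-[(−)-8-phenylmenthyl] hydrogen itaconate | C=C(CC(=O)O[C@@H]1C[C@H](C)CC[C@H]1C(C)(C)c1ccccc1)C(=O)O | intermediate
8 | 1-methyl 4-[(−)-8-phenylmenthyl] itaconate | C=C(CC(=O)O[C@@H]1C[C@H](C)CC[C@H]1C(C)(C)c1ccccc1)C(=O)OC | intermediate
9 | lithium dienolate of 8 (deprotonated at C8') | [Li+].[O-]C(=CC(=C)C(=O)OC)O[C@@H]1C[C@H](C)CC[C@H]1C(C)(C)c1ccccc1 | intermediate
10 | 1,6-adduct, 1-methyl 4-[(−)-8-phenylmenthyl] 3-[(3-acetoxy-4-methoxyphenyl)(3-bromo-4-hydroxy-5-methoxyphenyl)methyl]-2-methylidenebutanedioate (C7' arranged as in 16, C8' opposite to 16; written as the phenol) | COc1cc([C@@H](c2ccc(OC)c(OC(C)=O)c2)[C@@H](C(=C)C(=O)OC)C(=O)O[C@@H]2C[C@H](C)CC[C@H]2C(C)(C)c2ccccc2)cc(Br)c1O | intermediate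
11 | 3-methyl 2-[(−)-8-phenylmenthyl] (1S,2R,3R)-1-(3-bromo-4-hydroxy-5-methoxyphenyl)-7-hydroxy-6-methoxy-1,2,3,4-tetrahydronaphthalene-2,3-dicarboxylate | COc1cc([C@H]2c3cc(O)c(OC)cc3C[C@@H](C(=O)OC)[C@@H]2C(=O)O[C@@H]4C[C@H](C)CC[C@H]4C(C)(C)c4ccccc4)cc(Br)c1O | intermediate
12 | (−)-8-phenylmenthyl (1S,2R,3R)-1-(3-bromo-4-hydroxy-5-methoxyphenyl)-7-hydroxy-3-(hydroxymethyl)-6-methoxy-1,2,3,4-tetrahydronaphthalene-2-carboxylate | COc1cc([C@H]2c3cc(O)c(OC)cc3C[C@@H](CO)[C@@H]2C(=O)O[C@@H]4C[C@H](C)CC[C@H]4C(C)(C)c4ccccc4)cc(Br)c1O | intermediate
13 | tri-O-benzyl ether of 12 (O4, O4', O9) | COc1cc([C@H]2c3cc(OCc4ccccc4)c(OC)cc3C[C@@H](COCc4ccccc4)[C@@H]2C(=O)O[C@@H]4C[C@H](C)CC[C@H]4C(C)(C)c4ccccc4)cc(Br)c1OCc1ccccc1 | intermediate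
14 | {(1S,2R,3R)-7-(benzyloxy)-1-[4-(benzyloxy)-3-bromo-5-methoxyphenyl]-3-[(benzyloxy)methyl]-6-methoxy-1,2,3,4-tetrahydronaphthalen-2-yl}methanol | COc1cc([C@H]2c3cc(OCc4ccccc4)c(OC)cc3C[C@@H](COCc4ccccc4)[C@@H]2CO)cc(Br)c1OCc1ccccc1 | intermediate
15 | sodium 9'-O-sulfate of 14 | COc1cc([C@H]2c3cc(OCc4ccccc4)c(OC)cc3C[C@@H](COCc4ccccc4)[C@@H]2COS(=O)(=O)[O-])cc(Br)c1OCc1ccccc1.[Na+] | intermediate
16 | (+)-isolariciresinol 9'-O-(hydrogen sulfate), (7'S,8R,8'R) | COc1cc([C@H]2c3cc(O)c(OC)cc3C[C@@H](CO)[C@@H]2COS(=O)(=O)O)ccc1O | target

**Totals and risks**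
Total steps: 9. Longest linear sequence: 8 steps (steps 2 to 9).

1. Step 4.
   - What may go wrong: once the first bond has formed, the exocyclic double bond may drift into conjugation with C9', and methoxide may add to it faster than the ring A phenolate closes ring B. The sequence would then stall at the open chain.
   - The fallback sets out from 10, isolated by quenching the first stage at −78 °C with acetic acid. It swaps the polar closure for a radical one.
   - Brief K2CO3/MeOH at 0 °C should give the open-chain bisphenol F1.
   - N-iodosuccinimide in MeCN should iodinate F1 only at C1, para to O4–H, because every activated position of ring C is occupied. This gives the aryl iodide F2.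
   - Bu3SnH/AIBN in toluene at 80 °C should abstract iodine in preference to bromine. The aryl radical should then close ring B by the known 6-endo-trig addition to an α-substituted acrylate, giving the tetralin diester epimer mixture F3.
   - NaOMe in MeOH then equilibrates C8 and C8', and the route is rejoined at 11.

2. Step 1.
   - What may go wrong: para-aminoalkylation of the deactivated bromophenol may be slow, and the quinone methide may oligomerise during the hot acetylative elimination.
   - The fallback sets out from 1 and 2 and builds C7' by an organometallic addition instead.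
   - Iodination of 1 (N-iodosuccinimide, para to OH) should give 2-bromo-4-iodo-6-methoxyphenol F4.
   - Acetylation of 2 (Ac2O, pyridine) should give 3-acetoxy-4-methoxybenzaldehyde F5.
   - iPrMgCl·LiCl (2.1 equiv, THF, −20 °C) should deprotonate F4 and exchange only its iodine. Addition of the aryl magnesium species to F5 at −40 °C should give the benzhydrol F6.
   - Mild acid-catalysed dehydration of this para-hydroxybenzhydrol (cat. TsOH, MgSO4, CH2Cl2) comes back to the route at 4.

3. Step 2.
   - What may go wrong: alcoholysis by the hindered alcohol may be sluggish, and the long heating lets the exocyclic double bond of 5 drift into the ring, which leads to citraconate esters.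
   - The fallback sets out from 6 and couples it with a pre-differentiated half ester.
   - Commercial dimethyl itaconate is saponified with one equivalent of LiOH (THF/H2O, 0 °C) at its non-conjugated, more reactive ester, giving 1-methyl hydrogen itaconate F7.
   - Steglich esterification of F7 with 6 (DCC, cat. DMAP, CH2Cl2, 0 °C) comes back to the route at 8 and bypasses 7.

**Further compounds**
F1 | step 4 | open-chain bisphenol (10 without the acetyl group) | COc1cc([C@@H](c2ccc(OC)c(O)c2)[C@@H](C(=C)C(=O)OC)C(=O)O[C@@H]2C[C@H](C)CC[C@H]2C(C)(C)c2ccccc2)cc(Br)c1O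
F2 | step 4 | aryl iodide (F1 iodinated at C1 of ring A) | COc1cc([C@@H](c2cc(O)c(OC)cc2I)[C@@H](C(=C)C(=O)OC)C(=O)O[C@@H]2C[C@H](C)CC[C@H]2C(C)(C)c2ccccc2)cc(Br)c1O
F3 | step 4 | tetralin diester epimer mixture (C7' as in 11, C8' opposite to 11, C8 undefined) | COc1cc([C@H]2c3cc(O)c(OC)cc3CC(C(=O)OC)[C@H]2C(=O)O[C@@H]4C[C@H](C)CC[C@H]4C(C)(C)c4ccccc4)cc(Br)c1O
F4 | step 1 | 2-bromo-4-iodo-6-methoxyphenol | COc1cc(I)cc(Br)c1O
F5 | step 1 | 3-acetoxy-4-methoxybenzaldehyde | COc1ccc(C=O)cc1OC(C)=O
F6 | step 1 | benzhydrol, 5-[(3-bromo-4-hydroxy-5-methoxyphenyl)(hydroxy)methyl]-2-methoxyphenyl acetate (racemic) | COc1cc(C(O)c2ccc(OC)c(OC(C)=O)c2)cc(Br)c1O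
F7 | step 2 | 1-methyl hydrogen itaconate (3-(methoxycarbonyl)but-3-enoic acid) | C=C(CC(=O)O)C(=O)OC
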